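**No clock.** The starting rate cannot give the moment when half of X is gone in this flask, which we call the mark: G turns X into Z at a pace that sinks with X, while G itself leaves the round by pairing into G2 and by turning into Q, both off-cycle forms.

X 10 mM; G 1.0 µM

    2 G → G2 (k1 = 12700 /M/s)
    X + G → Z + G, rate k2*[X]^2*[G]/(1 + ([X]/Kh2)^2) (Kh2 = 11.1 mM, k2 = 4.25 × 10⁶ /M²/s)
    G → Q (k3 = 0.0178 /s)

- a step written with two of one species runs at k times the square of its concentration and takes two of it each time
- a form made of two catalysts counts as two
- charge of X (flask): 10 mM

- the form that holds most of the catalyst when 50% of the X are converted (Q / G2 / G)
- its share of the catalyst then

**Times first.** At the charge, G has a half-life of 38.9 s against the turn into Q and 39.4 s against pairing. At the starting rate of 0.235 mM/s the 5.00 mM to convert take 21.3 s, less than either, so our first estimate puts the mark early, with G still the main form. But with 5.00 mM of X left, each G works at 37.7% of its starting pace, so that estimate falls.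

**Working time.** We stop counting clock seconds and add up what each mM of X costs at its own pace, which comes to 33.1 s: this is the working time W, the seconds of work by the full charge of G that the mark costs. The objection is that G fades. Pairing at the charge takes G 1.43 times as fast as the turn into Q, and the two together let the charge deliver 34.9 s of work over the whole run, more than W, so we reckon the mark late, at 144 s.

**The shares.** A second doubt is that pairing might upset the count of Q, but Q grows at its constant times G, and W adds up that same G over the time, so the share in Q is the constant of that turn times W, 58.9%. G then stands at 3.33%, and G2, counted as two, takes the remaining 37.8%, so the largest form is Q.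

**The forecast.** The forecast names Q at 58.9%, within 57.5% to 60.5%, on the ground that “Both are independent of X, so G(t) integrates exactly”.

**The result.** The simulated flask gives Q at 58.9% when the mark is reached at 144 s, with G2 holding 37.8% of the catalyst. In the flask with twice the G, the same conversion costs the doubled charge half of W, 16.6 s, while each G at that charge pairs at twice its pace, and our reckoning then puts the mark at 34.8 s, a factor of 0.242 on the time of this flask. The run with twice the G gives a factor of 0.242.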